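(The numbers are those of an exercise.)

A small charge of G, 2.5 mol% on E, had to turn over many times, so I took the Z of these flasks to be born through the run rather than at its start, and I reckoned each flask by how old its Z became.

    E + G ⇌ E.G (K1 = 51 M⁻¹, k1 = 1410 M⁻¹ h⁻¹)
    Q + E.G ⇌ Q.E.G (K2 = 20 M⁻¹, k2 = 252 M⁻¹ h⁻¹)
    Q.E.G → G + Z (k3 = 99.9 h⁻¹)
    E ⇌ X (K4 = 3.70, k4 = 0.0123 h⁻¹)
    Z ⇌ L (K5 = 2.42, k5 = 0.00212 h⁻¹)

in all of them: G 2.5 mol%
- cedar: E 12 mM (fed, over 16.0 h); Q 0.700 equiv; time 20 h; a stirred flask in which E is dosed at a steady rate over 16.0 h without added volume, worked up at 20 h
- ash: E 12 mM; Q 0.700 equiv; time 20 h; a closed flask charged with all of it at once and left for 20 h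
- maple: E 12 mM; Q 0.700 equiv; one stirred flow tank at steady state, fed with the mixture as stated, mean residence time 20 h
- oak: E 12 mM; Q 0.700 equiv (fed, over 16.0 h); time 20 h; a stirred flask in which Q is dosed at a steady rate over 16.0 h without added volume, worked up at 20 h

- the set-up with the highest share of Z in all that became Z or L, at the outlet or at the end ("none" if the first two lie within 2 percentage points) (cedar / ash / maple / oak / none)
- share of Z in all that became Z or L, at the outlet or at the end, cedar
- share of Z in all that became Z or L, at the outlet or at the end, ash
- share of Z in all that became Z or L, at the outlet or at the end, maple
- share of Z in all that became Z or L, at the outlet or at the end, oak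

- the stated concentrations are those of everything mixed, before any reaction; amounts are the same in each set-up
- the feed brings no volume worth counting
- run time (cedar): 20 h

How far could a parcel of Z drift? The Z to L step is first order both ways, so I integrated it in closed form: the fraction of a parcel still Z fell exponentially from the whole towards 29.2%, its floor under thermodynamic control, at the forward and back constants added, a drift rate of 0.00300 h⁻¹. The half-life of Z by the forward step alone was longer than the run, and a parcel as old as the run kept 95.9%.

What should maple give, with its ages spread exponentially around the residence time? Averaging the same curve over those ages gave 96.0%.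

Could dosing separate ash, cedar and oak? I gave ash steady production, a mean age of 10.0 h and a share of 97.9%. For cedar and oak alike I let production rise from nothing until dosing ended and stop there, a crude assumption that gave a mean age of 9.33 h and a share of 98.0%. My top two were level, and even ash stood 0.10 percentage points lower, less than the margin, so I said none.

The forecast gave cedar 98.3%, ash 97.7%, maple 96% and oak 98.4%, and its answer was none, on the ground that “the only loss is the slow Z→L drift”. It agreed with me on maple and on the answer, but stood a little apart from my shares for the other flasks.

The simulation gave cedar 98.3%, ash 97.7%, maple 96.0% and oak 98.4%, and the answer none.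

The forecast stood, but its share for oak would not have held in a run ten times as long, the largest single effect shown on oak. Through the drift rate, the 98.4% of oak read as a single Z age of 7.51 h. Oak left until 200 h lost 23 points and stood at 75.0%, above the 68.1% kept by a parcel as old as that run, and its share read as a single Z age of 145 h.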